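**Direct plan and its weak points**

A direct plan would grow the chain one ring at a time from ring A to ring F, with benzyl ethers throughout and hydrogenolysis at the end.
It would first make the ring AB phenol A1 by building ring A onto a ring B aryloxyacetate (acetoacetate dianion Claisen, then Dieckmann aromatisation).
Rings C, E and F would each come from an Ullmann coupling with 2,6-bis(benzyloxy)-4-bromobenzaldehyde A2 followed by a Dakin oxidation; ring D would enter as 2,3,4-tris(benzyloxy)-6-bromobenzaldehyde A3.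
Weak point 1, the run-up to A1: about nine linear steps for one diaryl ether, several of them protecting-group changes (MOM on and off, acetate to benzyl) that build nothing.
Weak point 2, the Ullmann coupling of the ring ABC phenol A4 with A3: a di-ortho-substituted phenol meets an ortho-substituted bromide late in the route, and A3 itself needs formylation, demethylation and re-benzylation.
Weak point 3, the repeated coupling and Dakin pair: each ring costs a copper coupling of a hindered phenol and a peracid oxidation on an ever larger, more electron-rich oligomer, in one linear line of more than twenty steps.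

**Retrosynthetic overview of the new route**

Ring D is the only ring that is not a commercial phenol: C1 (O to ring C), C2 (H), C3–C5 (OH) and C6 (O to ring E) give five oxygenated carbons in a row and the only ortho diether.
Ring D is cut into dimethyl squarate (C3–C6 with their four oxygens) and an aryloxyvinyl unit (C1–C2 plus the ring C ether oxygen, from 2,6-dimethoxyphenol and trichloroethylene); a Liebeskind–Moore ring expansion closes it and leaves the C6 hydroxyl as the only free OH.
Rings A, B, C, E and F are bought with all their oxygens in place; ring D is the only ring formed, then ring EF is attached at O6 of ring D, then ring B, then ring A.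
Each of these ether bonds comes from one cycle: iridium-catalysed borylation of the single unhindered C–H (para to the ether oxygen of a 2,6-dimethoxyphenoxy ring), then Chan–Lam coupling with the next phenol.
The design therefore has no de novo ring A, no protecting-group change (methyl ethers throughout, one global cleavage), no coupling at the crowded C1 of ring D and no Dakin oxidation.

Key step: step 6

Remark: the target has no stereocentre; rings are lettered A to F from the 2,4,6-trihydroxyphenyl end and ring D is numbered as above. Compounds 12, 13 and 15 are racemic, and their single stereocentre disappears in step 6.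

**Route**

Step 1
Reactants: 1 2,6-dimethoxyphenol; 2 (3,4,5-trimethoxyphenyl)boronic acid
Product: 3 1,3-dimethoxy-2-(3,4,5-trimethoxyphenoxy)benzene
Conditions: 2 (2 equiv), Cu(OAc)2 (2 equiv), pyridine (5 equiv), 4 Å molecular sieves, CH2Cl2, dry air, rt
Reagents that add atoms: none
Why: Chan–Lam coupling; transmetalation of the unhindered arylboronic acid to divalent copper and C–O reductive elimination tolerate the two ortho methoxy groups of the phenol at room temperature.

Step 2
Reactants: 3 1,3-dimethoxy-2-(3,4,5-trimethoxyphenoxy)benzene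
Product: 5 [3,5-dimethoxy-4-(3,4,5-trimethoxyphenoxy)phenyl]boronic acid, via pinacol boronate 4 (not isolated)
Conditions: [Ir(OMe)(cod)]2 (1.5 mol %), 4,4'-di-tert-butyl-2,2'-bipyridine (3 mol %), B2pin2 (0.6 equiv), THF, 80 °C; then NaIO4, NH4OAc, acetone–H2O, rt
Reagents that add atoms: bis(pinacolato)diboron CC1(C)OB(OC1(C)C)B1OC(C)(C)C(C)(C)O1; water O
Why: Iridium-catalysed aromatic C–H borylation is sterically controlled, and the C–H para to the ether oxygen of ring E is the only one in 3 without an ortho substituent; periodate cleavage of the pinacol ester then frees the boronic acid.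

Step 3
Reactants: 1 2,6-dimethoxyphenol; 6 trichloroethylene
Product: 7 2-{[(E)-1,2-dichloroethenyl]oxy}-1,3-dimethoxybenzene
Conditions: K2CO3 (1.5 equiv), 6 (1.5 equiv), DMF, 70 °C
Reagents that add atoms: none
Why: Nucleophilic vinylic substitution by elimination–addition; base turns trichloroethylene into dichloroacetylene in the flask, and anti addition of the phenoxide gives the E ether.

Step 4
Reactants: 7 2-{[(E)-1,2-dichloroethenyl]oxy}-1,3-dimethoxybenzene; 8 dimethyl squarate (3,4-dimethoxycyclobut-3-ene-1,2-dione)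
Product: 12 4-[(2,6-dimethoxyphenoxy)ethynyl]-2,3,4-trimethoxycyclobut-2-en-1-one (racemic), via chloroethynyl ether 9 (not isolated), via lithium acetylide 10 (not isolated), via lithium alkoxide 11 (not isolated)
Conditions: n-BuLi (2.05 equiv), THF, −78 → −40 °C; 8 (0.9 equiv), −78 °C; MeOTf (1.5 equiv), −78 → 0 °C
Reagents that add atoms: methyl trifluoromethanesulfonate COS(=O)(=O)C(F)(F)F
Why: Elimination of HCl and chlorine–lithium exchange give the lithium alkynyl ether, which adds 1,2 to one squarate carbonyl (the alkoxide formed shields the second), and the tertiary alkoxide is O-methylated in the same flask.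

Step 5
Reactants: 12 4-[(2,6-dimethoxyphenoxy)ethynyl]-2,3,4-trimethoxycyclobut-2-en-1-one
Product: 13 4-[(Z)-2-(2,6-dimethoxyphenoxy)ethenyl]-2,3,4-trimethoxycyclobut-2-en-1-one (racemic)
Conditions: H2 (1 atm), Pd/CaCO3 poisoned with Pb(OAc)2, quinoline, EtOAc, rt
Reagents that add atoms: none
Why: Lindlar semihydrogenation adds hydrogen syn to the alkynyl ether and stops at the Z enol ether, while the tetrasubstituted ring alkene is not reduced.

Step 6
Reactants: 13 4-[(Z)-2-(2,6-dimethoxyphenoxy)ethenyl]-2,3,4-trimethoxycyclobut-2-en-1-one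
Product: 16 6-(2,6-dimethoxyphenoxy)-2,3,4-trimethoxyphenol, via dienylketene 14 (not isolated), via cyclohexadienone 15 (not isolated)
Conditions: toluene (degassed, 0.02 M), 110 °C
Reagents that add atoms: none
Why: Liebeskind–Moore ring expansion: thermal conrotatory 4π opening of the cyclobutenone, in which the C4 methoxy group rotates outward and so places the aryloxyvinyl group cis to the new ketene, gives dienylketene 14. A 6π electrocyclization then closes ring D as the six-membered dienone 15 by joining the former carbonyl carbon (C6 of ring D) to the aryloxy-bearing vinyl carbon (C1), and enolization aromatizes it. The closest known reaction type is the thermolysis of 4-alkenyl-4-alkoxy-2,3-dialkoxycyclobutenones to hydroquinone monoethers. No stereocentre remains, because the sp3 carbon of 15 is lost on enolization. The regiochemistry is fixed by connectivity and not by reagent control: the ketene oxygen can only end up on C6, between the C5 methoxy and the C1 aryl ether, as the only free hydroxyl, while the carbinol oxygen methylated in step 4 becomes the C3 methoxy next to the lone C2–H. The ketene terminus is unsubstituted, so the inward aryloxy group of the Z alkene meets little strain on closure, and the two ortho methoxy groups of ring C leave the aryl vinyl ether no sigmatropic escape.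

Step 7
Reactants: 16 6-(2,6-dimethoxyphenoxy)-2,3,4-trimethoxyphenol; 5 [3,5-dimethoxy-4-(3,4,5-trimethoxyphenoxy)phenyl]boronic acid
Product: 17 1-(2,6-dimethoxyphenoxy)-2-[3,5-dimethoxy-4-(3,4,5-trimethoxyphenoxy)phenoxy]-3,4,5-trimethoxybenzene (ring CDEF tetramer)
Conditions: 5 (2 equiv), Cu(OAc)2 (2 equiv), pyridine (5 equiv), 4 Å molecular sieves, CH2Cl2, dry air, rt
Reagents that add atoms: none
Why: Chan–Lam coupling; the boronic acid has no ortho substituent and phenol 16 has no free ortho or para position, so oxidative C–C coupling of the phenol cannot compete with O-arylation.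

Step 8
Reactants: 17 ring CDEF tetramer
Product: 19 {4-[2-[3,5-dimethoxy-4-(3,4,5-trimethoxyphenoxy)phenoxy]-3,4,5-trimethoxyphenoxy]-3,5-dimethoxyphenyl}boronic acid, via pinacol boronate 18 (not isolated)
Conditions: [Ir(OMe)(cod)]2 (2 mol %), 4,4'-di-tert-butyl-2,2'-bipyridine (4 mol %), B2pin2 (0.6 equiv), THF, 80 °C; then NaIO4, NH4OAc, acetone–H2O, rt
Reagents that add atoms: bis(pinacolato)diboron CC1(C)OB(OC1(C)C)B1OC(C)(C)C(C)(C)O1; water O
Why: Iridium-catalysed aromatic C–H borylation; in 17 only the C–H para to the ether oxygen of ring C has no ortho substituent, since every hydrogen of rings D, E and F lies between two oxygen substituents.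

Step 9
Reactants: 19 ring CDEF boronic acid; 1 2,6-dimethoxyphenol
Product: 20 1-[4-(2,6-dimethoxyphenoxy)-2,6-dimethoxyphenoxy]-2-[3,5-dimethoxy-4-(3,4,5-trimethoxyphenoxy)phenoxy]-3,4,5-trimethoxybenzene (ring BCDEF pentamer)
Conditions: 1 (3 equiv), Cu(OAc)2 (2 equiv), pyridine (5 equiv), 4 Å molecular sieves, CH2Cl2, dry air, rt
Reagents that add atoms: none
Why: Chan–Lam coupling; the cheap phenol is used in excess so that its oxidative self-coupling does not limit conversion of the boronic acid, and the new ring B again offers a single unhindered C–H for the next cycle.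

Step 10
Reactants: 20 ring BCDEF pentamer
Product: 22 {4-[4-[2-[3,5-dimethoxy-4-(3,4,5-trimethoxyphenoxy)phenoxy]-3,4,5-trimethoxyphenoxy]-2,6-dimethoxyphenoxy]-3,5-dimethoxyphenyl}boronic acid, via pinacol boronate 21 (not isolated)
Conditions: [Ir(OMe)(cod)]2 (2 mol %), 4,4'-di-tert-butyl-2,2'-bipyridine (4 mol %), B2pin2 (0.6 equiv), THF, 80 °C; then NaIO4, NH4OAc, acetone–H2O, rt
Reagents that add atoms: bis(pinacolato)diboron CC1(C)OB(OC1(C)C)B1OC(C)(C)C(C)(C)O1; water O
Why: Iridium-catalysed aromatic C–H borylation; the C–H para to the ether oxygen of ring B is now the only one without an ortho substituent.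

Step 11
Reactants: 22 ring BCDEF boronic acid; 23 2,4,6-trimethoxyphenol
Product: 24 pentadeca-O-methyl ether of the target (ring ABCDEF hexamer)
Conditions: 23 (3 equiv), Cu(OAc)2 (2 equiv), pyridine (5 equiv), 4 Å molecular sieves, CH2Cl2, dry air, rt
Reagents that add atoms: none
Why: Chan–Lam coupling; 2,4,6-trimethoxyphenol brings ring A with all its oxygens, and its blocked para position prevents oxidative self-coupling.

Step 12
Reactants: 24 pentadeca-O-methyl ether of the target
Product: 26 CNP0175585.0 (target hexamer), via aryl borate 25 (not isolated)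
Conditions: BBr3 (30 equiv), CH2Cl2, −78 °C → rt, Ar; then MeOH, 0 °C; H2O; concentrated and purified under Ar
Reagents that add atoms: none
Why: Lewis-acid ether cleavage; BBr3 cleaves all fifteen aryl methyl ethers by bromide attack at methyl, so no carbocation can alkylate the electron-rich rings, the diaryl ether bonds are inert, and hydrolysis of the aryl borates under argon frees the air-sensitive polyphenol.

**Compound list**

1 | 2,6-dimethoxyphenol | COc1cccc(OC)c1O | starting material
2 | (3,4,5-trimethoxyphenyl)boronic acid | COc1cc(B(O)O)cc(OC)c1OC | starting material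
3 | 1,3-dimethoxy-2-(3,4,5-trimethoxyphenoxy)benzene | COc1cccc(OC)c1Oc1cc(OC)c(OC)c(OC)c1 | intermediate
4 | 2-[3,5-dimethoxy-4-(3,4,5-trimethoxyphenoxy)phenyl]-4,4,5,5-tetramethyl-1,3,2-dioxaborolane | COc1cc(B2OC(C)(C)C(C)(C)O2)cc(OC)c1Oc1cc(OC)c(OC)c(OC)c1 | intermediate (not isolated)
5 | [3,5-dimethoxy-4-(3,4,5-trimethoxyphenoxy)phenyl]boronic acid | COc1cc(B(O)O)cc(OC)c1Oc1cc(OC)c(OC)c(OC)c1 | intermediate
6 | trichloroethylene | ClC=C(Cl)Cl | starting material
7 | 2-{[(E)-1,2-dichloroethenyl]oxy}-1,3-dimethoxybenzene | Cl/C=C(/Cl)Oc1c(OC)cccc1OC | intermediate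
8 | dimethyl squarate (3,4-dimethoxycyclobut-3-ene-1,2-dione) | COC1=C(OC)C(=O)C1=O | starting material
9 | 2-[(chloroethynyl)oxy]-1,3-dimethoxybenzene | ClC#COc1c(OC)cccc1OC | intermediate (not isolated)
10 | lithium 2-(2,6-dimethoxyphenoxy)ethyn-1-ide | [Li]C#COc1c(OC)cccc1OC | intermediate (not isolated)
11 | lithium 1-[(2,6-dimethoxyphenoxy)ethynyl]-2,3-dimethoxy-4-oxocyclobut-2-en-1-olate (racemic) | [Li+].[O-]C1(C#COc2c(OC)cccc2OC)C(OC)=C(OC)C1=O | intermediate (not isolated)
12 | 4-[(2,6-dimethoxyphenoxy)ethynyl]-2,3,4-trimethoxycyclobut-2-en-1-one (racemic) | COC1=C(OC)C(OC)(C#COc2c(OC)cccc2OC)C1=O | intermediate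
13 | 4-[(Z)-2-(2,6-dimethoxyphenoxy)ethenyl]-2,3,4-trimethoxycyclobut-2-en-1-one (racemic) | COC1=C(OC)C(OC)(/C=C\Oc2c(OC)cccc2OC)C1=O | intermediate
14 | (3Z,5Z)-6-(2,6-dimethoxyphenoxy)-2,3,4-trimethoxyhexa-1,3,5-trien-1-one (dienylketene) | O=C=C(OC)/C(OC)=C(/OC)\C=C/Oc1c(OC)cccc1OC | intermediate (not isolated)
15 | 6-(2,6-dimethoxyphenoxy)-2,3,4-trimethoxycyclohexa-2,4-dien-1-one (racemic) | COC1=C(OC)C(OC)=CC(Oc2c(OC)cccc2OC)C1=O | intermediate (not isolated)
16 | 6-(2,6-dimethoxyphenoxy)-2,3,4-trimethoxyphenol (ring CD phenol) | COc1cc(Oc2c(OC)cccc2OC)c(O)c(OC)c1OC | intermediate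
17 | 1-(2,6-dimethoxyphenoxy)-2-[3,5-dimethoxy-4-(3,4,5-trimethoxyphenoxy)phenoxy]-3,4,5-trimethoxybenzene (ring CDEF tetramer) | COc1cccc(OC)c1Oc1cc(OC)c(OC)c(OC)c1Oc1cc(OC)c(Oc2cc(OC)c(OC)c(OC)c2)c(OC)c1 | intermediate
18 | pinacol boronate of 17 at the para position of ring C | CC1(C)OB(OC1(C)C)c1cc(OC)c(Oc2cc(OC)c(OC)c(OC)c2Oc2cc(OC)c(Oc3cc(OC)c(OC)c(OC)c3)c(OC)c2)c(OC)c1 | intermediate (not isolated)
19 | {4-[2-[3,5-dimethoxy-4-(3,4,5-trimethoxyphenoxy)phenoxy]-3,4,5-trimethoxyphenoxy]-3,5-dimethoxyphenyl}boronic acid | OB(O)c1cc(OC)c(Oc2cc(OC)c(OC)c(OC)c2Oc2cc(OC)c(Oc3cc(OC)c(OC)c(OC)c3)c(OC)c2)c(OC)c1 | intermediate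
20 | 1-[4-(2,6-dimethoxyphenoxy)-2,6-dimethoxyphenoxy]-2-[3,5-dimethoxy-4-(3,4,5-trimethoxyphenoxy)phenoxy]-3,4,5-trimethoxybenzene (ring BCDEF pentamer) | COc1cccc(OC)c1Oc1cc(OC)c(Oc2cc(OC)c(OC)c(OC)c2Oc2cc(OC)c(Oc3cc(OC)c(OC)c(OC)c3)c(OC)c2)c(OC)c1 | intermediate
21 | pinacol boronate of 20 at the para position of ring B | CC1(C)OB(OC1(C)C)c1cc(OC)c(Oc2cc(OC)c(Oc3cc(OC)c(OC)c(OC)c3Oc3cc(OC)c(Oc4cc(OC)c(OC)c(OC)c4)c(OC)c3)c(OC)c2)c(OC)c1 | intermediate (not isolated)
22 | {4-[4-[2-[3,5-dimethoxy-4-(3,4,5-trimethoxyphenoxy)phenoxy]-3,4,5-trimethoxyphenoxy]-2,6-dimethoxyphenoxy]-3,5-dimethoxyphenyl}boronic acid | OB(O)c1cc(OC)c(Oc2cc(OC)c(Oc3cc(OC)c(OC)c(OC)c3Oc3cc(OC)c(Oc4cc(OC)c(OC)c(OC)c4)c(OC)c3)c(OC)c2)c(OC)c1 | intermediate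
23 | 2,4,6-trimethoxyphenol | COc1cc(OC)c(O)c(OC)c1 | starting material
24 | pentadeca-O-methyl ether of the target (ring ABCDEF hexamer) | COc1cc(OC)c(Oc2cc(OC)c(Oc3cc(OC)c(Oc4cc(OC)c(OC)c(OC)c4Oc4cc(OC)c(Oc5cc(OC)c(OC)c(OC)c5)c(OC)c4)c(OC)c3)c(OC)c2)c(OC)c1 | intermediate
25 | pentadecakis(dibromoboryl) ether of the target (aryl borate) | BrB(Br)Oc1cc(OB(Br)Br)c(Oc2cc(OB(Br)Br)c(Oc3cc(OB(Br)Br)c(Oc4cc(OB(Br)Br)c(OB(Br)Br)c(OB(Br)Br)c4Oc4cc(OB(Br)Br)c(Oc5cc(OB(Br)Br)c(OB(Br)Br)c(OB(Br)Br)c5)c(OB(Br)Br)c4)c(OB(Br)Br)c3)c(OB(Br)Br)c2)c(OB(Br)Br)c1 | intermediate (not isolated)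
26 | CNP0175585.0 (achiral hexameric phlorotannin) | Oc1cc(O)c(Oc2cc(O)c(Oc3cc(O)c(Oc4cc(O)c(O)c(O)c4Oc4cc(O)c(Oc5cc(O)c(O)c(O)c5)c(O)c4)c(O)c3)c(O)c2)c(O)c1 | target

**Step count and risks**

Total steps: 12. Longest linear sequence: 10 steps (steps 3 to 12, from 2,6-dimethoxyphenol); steps 1 and 2 form the ring EF branch that joins in step 7.

Steps most likely to fail:

1. Step 6 (ring expansion). The dienylketene 14 may be lost to dimerization before the 6π closure, which the inward aryloxy group could slow, or the Z enol ether may hydrolyse before ring opening. The fallback closes the ring at the alkyne stage. It sets out from 11, which would be protonated (aq. NH4Cl) instead of methylated to give 4-[(2,6-dimethoxyphenoxy)ethynyl]-4-hydroxy-2,3-dimethoxycyclobut-2-en-1-one F1. Its Moore rearrangement (p-xylene, 138 °C; ring opening, six-ring closure to a diradical, hydrogen transfer from the hydroxyl) should give 2,3-dimethoxy-5-(2,6-dimethoxyphenoxy)cyclohexa-2,5-diene-1,4-dione F2. Reduction (Na2S2O4, THF–H2O) would give 2,3-dimethoxy-5-(2,6-dimethoxyphenoxy)benzene-1,4-diol F3, and methylation of its less hindered hydroxyl, the one next to the ring C–H (MeI 1 equiv, K2CO3, acetone), would come back to 16.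

2. Step 7 (coupling of the ring CD phenol). Reductive elimination at the di-ortho-substituted, very electron-rich phenoxide may be slow, so that oxidation of 16 by divalent copper and air and protodeboronation of 5 take over. The fallback removes the oxidant. It sets out from 5, which would be converted (CuBr2, MeOH–H2O, 80 °C) into 5-bromo-1,3-dimethoxy-2-(3,4,5-trimethoxyphenoxy)benzene F4. An Ullmann-type coupling of F4 with 16 under argon (CuI, picolinic acid, K3PO4, DMSO, 90 °C) would come back to 17.

3. Step 12 (global demethylation). Partly demethylated borates may precipitate and leave some of the fifteen methyl ethers uncleaved, and the free polyphenol may oxidize in air during purification. The fallback isolates the product in protected form. It sets out from 24: the crude product of the BBr3 reaction would be acetylated (Ac2O, pyridine) to the pentadecaacetate of the target F5, which is stable to air and silica gel and can be separated from partly methylated material for recycling. Acid methanolysis (HCl in MeOH, Ar, rt) would then come back to 26.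

**Further compounds**

F1 | step 6 | 4-[(2,6-dimethoxyphenoxy)ethynyl]-4-hydroxy-2,3-dimethoxycyclobut-2-en-1-one (racemic) | COC1=C(OC)C(O)(C#COc2c(OC)cccc2OC)C1=O
F2 | step 6 | 2,3-dimethoxy-5-(2,6-dimethoxyphenoxy)cyclohexa-2,5-diene-1,4-dione | COC1=C(OC)C(=O)C(Oc2c(OC)cccc2OC)=CC1=O
F3 | step 6 | 2,3-dimethoxy-5-(2,6-dimethoxyphenoxy)benzene-1,4-diol | COc1c(OC)c(O)c(Oc2c(OC)cccc2OC)cc1O
F4 | step 7 | 5-bromo-1,3-dimethoxy-2-(3,4,5-trimethoxyphenoxy)benzene | COc1cc(Br)cc(OC)c1Oc1cc(OC)c(OC)c(OC)c1
F5 | step 12 | pentadecaacetate of the target | CC(=O)Oc1cc(OC(C)=O)c(Oc2cc(OC(C)=O)c(Oc3cc(OC(C)=O)c(Oc4cc(OC(C)=O)c(OC(C)=O)c(OC(C)=O)c4Oc4cc(OC(C)=O)c(Oc5cc(OC(C)=O)c(OC(C)=O)c(OC(C)=O)c5)c(OC(C)=O)c4)c(OC(C)=O)c3)c(OC(C)=O)c2)c(OC(C)=O)c1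
A1 | direct plan | 2,6-bis(benzyloxy)-4-[2,4,6-tris(benzyloxy)phenoxy]phenol (ring AB phenol) | Oc1c(OCc2ccccc2)cc(Oc2c(OCc3ccccc3)cc(OCc3ccccc3)cc2OCc2ccccc2)cc1OCc1ccccc1
A2 | direct plan | 2,6-bis(benzyloxy)-4-bromobenzaldehyde | O=Cc1c(OCc2ccccc2)cc(Br)cc1OCc1ccccc1
A3 | direct plan | 2,3,4-tris(benzyloxy)-6-bromobenzaldehyde | O=Cc1c(Br)cc(OCc2ccccc2)c(OCc2ccccc2)c1OCc1ccccc1
A4 | direct plan | 2,6-bis(benzyloxy)-4-{2,6-bis(benzyloxy)-4-[2,4,6-tris(benzyloxy)phenoxy]phenoxy}phenol (ring ABC phenol) | Oc1c(OCc2ccccc2)cc(Oc2c(OCc3ccccc3)cc(Oc3c(OCc4ccccc4)cc(OCc4ccccc4)cc3OCc3ccccc3)cc2OCc2ccccc2)cc1OCc1ccccc1
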